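The ratio of partner to substrate in Monday's charge is 3.07, against 3.00 in Saturday's run, so your hunch that Monday copies Saturday is right about the shape of the curve, but I doubt it about the clock, and I wouldn't quote Saturday's 47.1 % at 4.1 min.

| flask | substrate | partner | time |
|---|---|---|---|
| Saturday's | 150 mM | 450 mM |  |
| Friday's | 150 mM | 1400 mM |  |
| Sunday's | 450 mM | 450 mM |  |
| Monday's | 75.0 mM | 230 mM | 4.1 min |

| run | time / min | [target] / mM |
|---|---|---|
| Saturday's run | 0.16 | 5.8 |
| Saturday's run | 0.28 | 12.4 |
| Saturday's run | 0.48 | 19.8 |
| Saturday's run | 0.82 | 30.2 |
| Saturday's run | 1.4 | 45.6 |
| Saturday's run | 2.4 | 61.0 |
| Saturday's run | 4.1 | 70.7 |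
| Friday's run | 0.16 | 21.1 |
| Friday's run | 0.28 | 33.5 |
| Friday's run | 0.48 | 50.8 |
| Friday's run | 0.82 | 68.1 |
| Friday's run | 1.4 | 75.3 |
| Friday's run | 2.4 | 68.7 |
| Friday's run | 4.1 | 44.9 |
| Sunday's run | 0.16 | 22.2 |
| Sunday's run | 0.28 | 36.2 |
| Sunday's run | 0.48 | 57.6 |
| Sunday's run | 0.82 | 86.9 |
| Sunday's run | 1.4 | 124.6 |
| Sunday's run | 2.4 | 161.8 |
| Sunday's run | 4.1 | 193.0 |

(standard deviation of a reading: 0.8 mM)

1. order of the initial rate in [partner], near the charge of the Saturday's run, the rate being that where two percent of its substrate are target
2. order of the initial rate in [substrate], near the charge of the Saturday's run, the rate being that where two percent of its substrate are target (one fixed amount of target, the same in the runs compared)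
3. target in the Monday's run at 4.1 min, as a share of the substrate charged
4. which of these the readings show (nothing beyond the main steps / the second partner is lost in pairs / the product reacts on with the second partner / two substrates go astray together)

- Overall: substrate + partner -> target.
- Constant volume, constant temperature.
- "The second partner" is partner.
- An order is taken over about fifteen percent of the charge, up and down.

I compared the rates at one moment. Let S, P and R be substrate, target and partner, a the rate constant for making target and b the one for losing it. Friday's run shows that loss: with more partner than substrate in the charge, target fell from 75.3 mM to 44.9 mM. I gave each step one factor of partner: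

making = a·S·R, loss = b·P·R, so loss/making = (b/a)·P/S

R cancels from that ratio, where b/a is the selectivity factor. On these terms the comparison drifts with the shares, and R stands in both rates alike. The clock is then the partner-time, τ = ∫R dt, not the minute.

On Saturday's run, target reached a quarter of the charge at about

t = 1.09 min

I took mean partner as the mean of its start and end values, counting target made as partner gone. That gives the partner-time for a quarter of the charge:

τq = 472 mM·min

Monday's partner charge stands at 0.511 of Saturday's, and I took that ratio to hold at equal shares, so Monday's 4.1 min count as

2.10 min on Saturday's clock

A straight line between Saturday's readings there gives 37.5 %.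

The forecast gives orders of 1.02 and 1.04, Monday at 37.4 %, and the verdict "the product reacts on with the second partner", noting “With excess partner, this indicates target is consumed by partner”. My figure differs from its value by 0.10 percentage points, less than one reading's scatter of 0.533 % of Saturday's charge.

The flask gives 37.6 % for Monday, with orders of 1.0 and 1.0, and the verdict "the product reacts on with the second partner". The fit with two substrates going astray together leaves a root mean square residual of 23 in units of the scatter.

    substrate + partner ⇌ target (0.7080 /M/min, 0.02202 /min)
    target + partner → side product (0.3294 /M/min)

Sunday's run made target to a quarter of its substrate charge at 1.19 min, and Sunday's own mean partner, reckoned the same way, makes that 469 mM·min, against τq = 472 mM·min.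

(The data are simulated from invented constants; scatter was added.)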